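**Strategy.** The dihydropyran ring (ring C) is opened at C2–C3 at the enol ether oxidation level. Because C2 is a methylene flanked by O1 and the C3 methine, this bond can be made as a C2=C3 double bond by ring-closing metathesis between an O1 vinyl ether and a 2-arylallyl group on C4a, with loss of ethylene. The precursor is an acyclic aryl vinyl ether whose C4a side chain is delivered by a Claisen rearrangement from the same oxygen, which fixes O1 and C4 ortho to each other on the symmetric 2,6-dihydroxy-4-methoxybenzaldehyde core. Iridium-catalysed asymmetric hydrogenation of the resulting isoflav-2-ene then sets C3 as (R).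

Key step: step 7

Assumption: 1,3-bis(methoxymethoxy)benzene (1) and 2,6-dihydroxy-4-methoxybenzaldehyde (9) are taken as catalogue compounds (each is otherwise one step from resorcinol or 2,4,6-trihydroxybenzaldehyde).

Remark: chroman numbering is used throughout (O1, C2, C3, C4, C4a, C5 to C8, C8a); ring A is the benzo ring, ring B the pendant aryl ring, ring C the pyran ring. By CIP analysis of the given SMILES the target is (3R).

**Step 1**
Reactants: 1 1,3-bis(methoxymethoxy)benzene; 2 prenyl bromide (1-bromo-3-methylbut-2-ene)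
Product: 4 1,3-bis(methoxymethoxy)-2-(3-methylbut-2-en-1-yl)benzene, via 2,6-bis(methoxymethoxy)phenyllithium 3 (not isolated)
Conditions: n-BuLi, THF, 0 °C; then CuI (10 mol%), 2, −78 °C to rt
Reagents that add atoms: none
Why: Directed ortho-metalation, in which both MOM ethers direct lithiation to the carbon between them, followed by copper-catalysed alkylation with the primary allylic bromide to give the linear prenyl group.

**Step 2**
Reactants: 4 1,3-bis(methoxymethoxy)-2-(3-methylbut-2-en-1-yl)benzene; 5 2-bromoprop-2-en-1-ol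
Product: 8 2-[2,4-bis(methoxymethoxy)-3-(3-methylbut-2-en-1-yl)phenyl]prop-2-en-1-ol, via aryllithium 6 (not isolated), via pinacol arylboronate 7 (not isolated)
Conditions: n-BuLi, TMEDA, THF, −20 to 0 °C; 2-isopropoxy-4,4,5,5-tetramethyl-1,3,2-dioxaborolane, −78 °C to rt; then 5, Pd(dppf)Cl2 (3 mol%), aq. K3PO4, 65 °C, one pot
Reagents that add atoms: none
Why: A second directed ortho-metalation can occur only ortho to one MOM group, and the aryllithium is trapped as the boronate and cross-coupled in the same pot with the vinylic bromide (one-pot metalation, borylation and Suzuki–Miyaura coupling), which should leave the free allylic alcohol untouched.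

**Step 3**
Reactants: 9 2,6-dihydroxy-4-methoxybenzaldehyde
Product: 10 2-hydroxy-4-methoxy-6-(methoxymethoxy)benzaldehyde
Conditions: MOMCl (1.05 equiv), iPr2NEt, CH2Cl2, 0 °C
Reagents that add atoms: chloromethyl methyl ether (MOMCl), COCCl
Why: Mono-protection of a symmetric bis-phenol (O-alkylation to the MOM acetal), which should stop after one group because the remaining hydroxyl is then locked in a hydrogen bond to the formyl oxygen.

**Step 4**
Reactants: 10 2-hydroxy-4-methoxy-6-(methoxymethoxy)benzaldehyde; 8 2-[2,4-bis(methoxymethoxy)-3-(3-methylbut-2-en-1-yl)phenyl]prop-2-en-1-ol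
Product: 11 2-({2-[2,4-bis(methoxymethoxy)-3-(3-methylbut-2-en-1-yl)phenyl]prop-2-en-1-yl}oxy)-4-methoxy-6-(methoxymethoxy)benzaldehyde
Conditions: PPh3, DIAD, THF, 0 °C to rt
Reagents that add atoms: none
Why: Mitsunobu etherification of the acidic ortho-formyl phenol with the primary allylic alcohol, in which SN2 and SN2′ attack give the same ether because the allyl unit is symmetric about its central carbon.

**Step 5**
Reactants: 11 the aryl 2-arylallyl ether
Product: 13 3-{2-[2,4-bis(methoxymethoxy)-3-(3-methylbut-2-en-1-yl)phenyl]prop-2-en-1-yl}-2-hydroxy-4-methoxy-6-(methoxymethoxy)benzaldehyde, via ortho-dienone 12 (not isolated)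
Conditions: N,N-diethylaniline, 185 °C, sealed tube
Reagents that add atoms: none
Why: Aromatic Claisen rearrangement ([3,3]-sigmatropic shift) to the only free ortho carbon (the other ortho position carries CHO) and tautomerisation of dienone 12, which places the future C4 on C4a and frees exactly the oxygen that becomes O1.

**Step 6**
Reactants: 13 the ortho-(2-arylallyl)phenol
Product: 14 3-{2-[2,4-bis(methoxymethoxy)-3-(3-methylbut-2-en-1-yl)phenyl]prop-2-en-1-yl}-2-(ethenyloxy)-4-methoxy-6-(methoxymethoxy)benzaldehyde
Conditions: vinyl acetate (excess), [Ir(cod)Cl]2 (2 mol%), Na2CO3 (0.6 equiv), toluene, 100 °C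
Reagents that add atoms: vinyl acetate, CC(=O)OC=C
Why: Iridium-catalysed transfer vinylation of a phenol with vinyl acetate; the only free hydroxyl is the one released in step 5, so the vinyl group, whose inner carbon becomes C2, should land on O1.

**Step 7**
Reactants: 14 the aryl vinyl ether diene
Product: 15 3-[2,4-bis(methoxymethoxy)-3-(3-methylbut-2-en-1-yl)phenyl]-5-methoxy-7-(methoxymethoxy)-4H-chromene-8-carbaldehyde
Conditions: second-generation Hoveyda–Grubbs catalyst RuCl2(H2IMes)(=CH-C6H4-2-OiPr) (5–10 mol%), 1,4-benzoquinone (10 mol%), toluene (0.005 M), 80–100 °C, argon sparge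
Reagents that add atoms: none
Why: Olefin metathesis by the Chauvin mechanism: the ruthenium alkylidene exchanges with the O1 vinyl ether, the resulting Ru=CH–OAr carbene adds across the 1,1-disubstituted alkene held on C4a to give a ruthenacyclobutane, and cycloreversion releases the C2=C3 enol ether and, after turnover, ethylene. The closest known reaction type is ring-closing metathesis of 2-allylaryl vinyl ethers to 4H-chromenes and of enol ether/1,1-disubstituted alkene pairs to trisubstituted cyclic enol ethers. The pyran ring closes as a six-membered ring-closing metathesis in which both carbons of the new double bond (C2 and C3) become ring members, the entropic cost being low because C8a–C4a of ring A holds the two alkenes in a 1,6 relationship. No stereocentre is formed here: C3 leaves the step as a prochiral sp2 carbon and is set in step 8 by the chiral iridium catalyst. The step needs chemoselectivity for the two terminal alkenes over the trisubstituted prenyl olefin and freedom from double-bond migration; the first should be secured by the low metathesis reactivity of trisubstituted alkyl olefins and by high dilution, the second by the benzoquinone additive, which intercepts ruthenium hydrides.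

**Step 8**
Reactants: 15 the 3-aryl-4H-chromene
Product: 16 (3R)-3-[2,4-bis(methoxymethoxy)-3-(3-methylbut-2-en-1-yl)phenyl]-5-methoxy-7-(methoxymethoxy)-3,4-dihydro-2H-chromene-8-carbaldehyde
Conditions: H2 (30–50 bar), [Ir(cod)(tBu-PHOX)]BArF (2 mol%; PHOX = 2-(2-diphenylphosphinophenyl)-4-tert-butyloxazoline, BArF = B[3,5-(CF3)2C6H3]4; ligand antipode chosen for Si-face delivery at C3), CH2Cl2, rt
Reagents that add atoms: none
Why: Iridium P,N-ligand catalysed asymmetric hydrogenation of a trisubstituted, aryl-conjugated cyclic enol ether, in which the catalyst controls the face and addition of hydrogen to the Si face of C3 (C2 > C1′ > C4) gives (3R); the purely alkyl-substituted prenyl olefin and the aldehyde should react much more slowly with this catalyst class.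

**Step 9**
Reactants: 16 the tris-MOM (3R)-isoflavan
Product: 17 (3R)-3-[2,4-dihydroxy-3-(3-methylbut-2-en-1-yl)phenyl]-7-hydroxy-5-methoxy-3,4-dihydro-2H-chromene-8-carbaldehyde (target)
Conditions: HCl (3 M aq., catalytic), MeOH/THF, 40 °C; aqueous work-up
Reagents that add atoms: none
Why: Acid-catalysed transacetalisation of the three MOM acetals to methanol under conditions mild enough that the prenyl group should not cyclise onto its neighbouring phenols; C3 carries no acidifying group and cannot epimerise.

**Compound list**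
1 | 1,3-bis(methoxymethoxy)benzene | COCOc1cccc(OCOC)c1 | starting material
2 | prenyl bromide (1-bromo-3-methylbut-2-ene) | CC(C)=CCBr | starting material
3 | 2,6-bis(methoxymethoxy)phenyllithium | [Li]c1c(OCOC)cccc1OCOC | intermediate
4 | 1,3-bis(methoxymethoxy)-2-(3-methylbut-2-en-1-yl)benzene | COCOc1cccc(OCOC)c1CC=C(C)C | intermediate
5 | 2-bromoprop-2-en-1-ol | OCC(Br)=C | starting material
6 | [2,4-bis(methoxymethoxy)-3-(3-methylbut-2-en-1-yl)phenyl]lithium | [Li]c1ccc(OCOC)c(CC=C(C)C)c1OCOC | intermediate
7 | 2-[2,4-bis(methoxymethoxy)-3-(3-methylbut-2-en-1-yl)phenyl]-4,4,5,5-tetramethyl-1,3,2-dioxaborolane | CC1(C)OB(OC1(C)C)c1ccc(OCOC)c(CC=C(C)C)c1OCOC | intermediate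
8 | 2-[2,4-bis(methoxymethoxy)-3-(3-methylbut-2-en-1-yl)phenyl]prop-2-en-1-ol | OCC(=C)c1ccc(OCOC)c(CC=C(C)C)c1OCOC | intermediate
9 | 2,6-dihydroxy-4-methoxybenzaldehyde | COc1cc(O)c(C=O)c(O)c1 | starting material
10 | 2-hydroxy-4-methoxy-6-(methoxymethoxy)benzaldehyde | COCOc1cc(OC)cc(O)c1C=O | intermediate
11 | 2-({2-[2,4-bis(methoxymethoxy)-3-(3-methylbut-2-en-1-yl)phenyl]prop-2-en-1-yl}oxy)-4-methoxy-6-(methoxymethoxy)benzaldehyde | O=Cc1c(OCC(=C)c2ccc(OCOC)c(CC=C(C)C)c2OCOC)cc(OC)cc1OCOC | intermediate
12 | 5-{2-[2,4-bis(methoxymethoxy)-3-(3-methylbut-2-en-1-yl)phenyl]prop-2-en-1-yl}-4-methoxy-2-(methoxymethoxy)-6-oxocyclohexa-1,3-diene-1-carbaldehyde | O=CC1=C(OCOC)C=C(OC)C(CC(=C)c2ccc(OCOC)c(CC=C(C)C)c2OCOC)C1=O | intermediate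
13 | 3-{2-[2,4-bis(methoxymethoxy)-3-(3-methylbut-2-en-1-yl)phenyl]prop-2-en-1-yl}-2-hydroxy-4-methoxy-6-(methoxymethoxy)benzaldehyde | O=Cc1c(O)c(CC(=C)c2ccc(OCOC)c(CC=C(C)C)c2OCOC)c(OC)cc1OCOC | intermediate
14 | 3-{2-[2,4-bis(methoxymethoxy)-3-(3-methylbut-2-en-1-yl)phenyl]prop-2-en-1-yl}-2-(ethenyloxy)-4-methoxy-6-(methoxymethoxy)benzaldehyde | O=Cc1c(OC=C)c(CC(=C)c2ccc(OCOC)c(CC=C(C)C)c2OCOC)c(OC)cc1OCOC | intermediate
15 | 3-[2,4-bis(methoxymethoxy)-3-(3-methylbut-2-en-1-yl)phenyl]-5-methoxy-7-(methoxymethoxy)-4H-chromene-8-carbaldehyde | COc1cc(OCOC)c(C=O)c2c1CC(c1ccc(OCOC)c(CC=C(C)C)c1OCOC)=CO2 | intermediate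
16 | (3R)-3-[2,4-bis(methoxymethoxy)-3-(3-methylbut-2-en-1-yl)phenyl]-5-methoxy-7-(methoxymethoxy)-3,4-dihydro-2H-chromene-8-carbaldehyde | COc1cc(OCOC)c(C=O)c2c1C[C@H](c1ccc(OCOC)c(CC=C(C)C)c1OCOC)CO2 | intermediate
17 | (3R)-3-[2,4-dihydroxy-3-(3-methylbut-2-en-1-yl)phenyl]-7-hydroxy-5-methoxy-3,4-dihydro-2H-chromene-8-carbaldehyde | COc1cc(O)c(C=O)c2c1C[C@H](c1ccc(O)c(CC=C(C)C)c1O)CO2 | target

**Totals.** Total step count: 9. Longest linear sequence: 8 steps (steps 1, 2, 4, 5, 6, 7, 8, 9 from compound 1).

**Steps most likely to fail**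

Step 7 (ring-closing metathesis). The catalyst may be arrested as an unreactive ruthenium Fischer carbene, possibly chelated by the ortho formyl oxygen, and the hindered 1,1-disubstituted alkene may engage too slowly, so that double-bond migration or oligomerisation takes over. The fallback keeps the C2=C3 ring closure but performs it on the unhindered, closely precedented allyl analogue and attaches ring B afterwards. It sets out from 10: O-allylation (allyl bromide, K2CO3, DMF) should give 2-(allyloxy)-4-methoxy-6-(methoxymethoxy)benzaldehyde F1. Claisen rearrangement (N,N-diethylaniline, 185 °C) should give 3-allyl-2-hydroxy-4-methoxy-6-(methoxymethoxy)benzaldehyde F2. Vinyl transfer as in step 6 should give 3-allyl-2-(ethenyloxy)-4-methoxy-6-(methoxymethoxy)benzaldehyde F3. Ring-closing metathesis with the same ruthenium catalyst should give 5-methoxy-7-(methoxymethoxy)-4H-chromene-8-carbaldehyde F4. Addition of Br2 at −78 °C should give 2,3-dibromo-5-methoxy-7-(methoxymethoxy)chromane-8-carbaldehyde F5 (not isolated), which on treatment with Et3N should lose HBr to give 3-bromo-5-methoxy-7-(methoxymethoxy)-4H-chromene-8-carbaldehyde F6. Suzuki–Miyaura coupling of F6 with boronate 7 (isolated in this variant; Pd(dppf)Cl2, aq. K3PO4) comes back to the route at 15.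

Step 8 (asymmetric hydrogenation). The prenyl double bond may be over-reduced, facial discrimination at C3 may be insufficient, and the acidic iridium hydride may isomerise the enol ether. The fallback replaces hydrogen gas by an organocatalytic hydride transfer that cannot touch an isolated alkene. It sets out from 15: acidic methanolysis (HCl, MeOH/THF) should remove the three MOM groups while the enol ether equilibrates, through the C3 cation stabilised by ring B, to the conjugated 2H-chromene 3-[2,4-dihydroxy-3-(3-methylbut-2-en-1-yl)phenyl]-7-hydroxy-5-methoxy-2H-chromene-8-carbaldehyde F7. A chiral phosphoric acid (TRIP, antipode chosen for the (3R) product) should then protonate C4 to give the ortho-quinone methide of ring B, and a Hantzsch ester should deliver hydride to C3 within the chiral ion pair (phosphoric acid catalysed transfer hydrogenation of ortho-hydroxystyrenes). The fallback comes back to the route at 17.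

Step 6 (O-vinylation). Vinyl transfer to a hindered, hydrogen-bonded phenol may be incomplete, and the phenol may instead add across the neighbouring 1,1-disubstituted alkene (intramolecular hydroalkoxylation). The fallback builds the vinyl ether by alkylation and elimination instead of metal-catalysed transfer. It sets out from 13: alkylation with excess 1,2-dibromoethane (K2CO3, DMF, 60 °C) should give 3-{2-[2,4-bis(methoxymethoxy)-3-(3-methylbut-2-en-1-yl)phenyl]prop-2-en-1-yl}-2-(2-bromoethoxy)-4-methoxy-6-(methoxymethoxy)benzaldehyde F8, and E2 elimination (KOtBu, THF, 0 °C, short contact time) comes back to the route at 14.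

**Further compounds**
F1 | step 7 | 2-(allyloxy)-4-methoxy-6-(methoxymethoxy)benzaldehyde | O=Cc1c(OCC=C)cc(OC)cc1OCOC
F2 | step 7 | 3-allyl-2-hydroxy-4-methoxy-6-(methoxymethoxy)benzaldehyde | O=Cc1c(O)c(CC=C)c(OC)cc1OCOC
F3 | step 7 | 3-allyl-2-(ethenyloxy)-4-methoxy-6-(methoxymethoxy)benzaldehyde | O=Cc1c(OC=C)c(CC=C)c(OC)cc1OCOC
F4 | step 7 | 5-methoxy-7-(methoxymethoxy)-4H-chromene-8-carbaldehyde | COc1cc(OCOC)c(C=O)c2c1CC=CO2
F5 | step 7 | 2,3-dibromo-5-methoxy-7-(methoxymethoxy)chromane-8-carbaldehyde | COc1cc(OCOC)c(C=O)c2c1CC(Br)C(Br)O2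
F6 | step 7 | 3-bromo-5-methoxy-7-(methoxymethoxy)-4H-chromene-8-carbaldehyde | COc1cc(OCOC)c(C=O)c2c1CC(Br)=CO2
F7 | step 8 | 3-[2,4-dihydroxy-3-(3-methylbut-2-en-1-yl)phenyl]-7-hydroxy-5-methoxy-2H-chromene-8-carbaldehyde | COc1cc(O)c(C=O)c2c1C=C(c1ccc(O)c(CC=C(C)C)c1O)CO2
F8 | step 6 | 3-{2-[2,4-bis(methoxymethoxy)-3-(3-methylbut-2-en-1-yl)phenyl]prop-2-en-1-yl}-2-(2-bromoethoxy)-4-methoxy-6-(methoxymethoxy)benzaldehyde | O=Cc1c(OCCBr)c(CC(=C)c2ccc(OCOC)c(CC=C(C)C)c2OCOC)c(OC)cc1OCOC
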